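We read Monday's at 80 min and Friday's at 50 min, so we must ask what a finished flask holds and whether each has finished by its reading.

| flask | substrate | coupling partner | scavenger | free catalyst | temperature | remark | time |
|---|---|---|---|---|---|---|---|
| birch | 0.26 M | 0.30 equiv | 1.2 equiv | 0.53 mol% | 25 °C | run made earlier |  |
| oak | 0.26 M | 0.45 equiv | 1.2 equiv | 0.53 mol% | 36 °C | run made earlier |  |
| maple | 0.26 M | 0.60 equiv | 1.2 equiv | 0.8 mol% | 25 °C | run made earlier |  |
| Monday's | 0.26 M | 0.600 equiv | 1.20 equiv | 0.53 mol% |  | at 20 °C throughout | 80 min |
| Friday's | 0.26 M | 0.600 equiv | 1.20 equiv | 0.53 mol% |  | at 20 °C until 25 min, from then on at 40 °C | 50 min |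

| run | time / min | target / % | substrate / % |
|---|---|---|---|
| birch | 4.00 | 21.5 | 78.3 |
| birch | 12.0 | 29.5 | 69.7 |
| birch | 25.0 | 29.6 | 68.7 |
| birch | 40.0 | 29.8 | 69.6 |
| birch | 50.0 | 30.1 | 69.6 |
| oak | 2.00 | 20.2 | 79.5 |
| oak | 4.00 | 31.9 | 68.8 |
| oak | 6.00 | 38.1 | 60.9 |
| oak | 12.0 | 44.1 | 55.3 |
| oak | 25.0 | 44.8 | 54.5 |
| maple | 4.00 | 47.9 | 50.4 |
| maple | 12.0 | 60.0 | 39.3 |
| maple | 25.0 | 60.7 | 39.3 |
| maple | 40.0 | 59.8 | 39.7 |
| maple | 50.0 | 60.2 | 39.9 |

(scatter of a reading: 0.5 percentage points)

1. the flask that ends with the higher amount of target, in percent of the substrate charged, or "neither" when 2 percentage points or less lies between them (Monday's / Friday's / neither)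
2. final target, as a percentage of the substrate charged, in Monday's
3. final target, as a percentage of the substrate charged, in Friday's



The plateaus read 30.1%, 44.8% and 60.2% for charges of 0.30 equiv, 0.45 equiv and 0.60 equiv, so one coupling partner appears to give one target, and the partner is the limiting reagent. Monday's and Friday's therefore share a ceiling of 60.0%. Dividing that charge by the catalyst loading gives the turnover bill, the turnovers each catalyst must make to use up the limiting charge: 113.

Birch's first reading shows a pace of about 10.1 /min, counted in turnovers, so the bill for Monday's or Friday's takes 11.2 min at that pace, which is shorter than Friday's cold stretch of 25 min. We therefore commit to the ceiling for both flasks.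

The weak link is that constant pace: oak's target gains less from 4.00 min to 6.00 min than in its first 2.00 min, and birch ran at 25 °C, not 20 °C. We reforge it as a decay of the partner. Birch's first reading gives 0.315 /min, and oak's gives 0.298 /min at 36 °C, so these two readings, which differ in partner charge as well as temperature, show no speed-up we can count on. If we cut the birch constant to a quarter and give no credit for Friday's heating, we reckon 1.95% of the partner remaining at 50 min. On that reckoning the cost is 1.2 percentage points of target, within the margin of 2 points.

The forecast gives 60% for Monday's (58% to 61%) and 60% for Friday's (57.5% to 61%), with neither ahead, and judges that “Friday's is nearly finished before heating”.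

Monday's ends at 60.0% and Friday's at 60.0%, so the answer is neither.

    coupling partner + catalyst intermediate B → catalyst intermediate C (k = 12.0 /M/s, Ea = 36.0 kJ/mol)
    substrate + free catalyst → catalyst intermediate A (k = 7.40 /M/s, Ea = 44.0 kJ/mol)
    scavenger + released group → scavenged by-product (k = 0.300 /M/s, Ea = 43.0 kJ/mol)
    coupling partner + released group ⇌ idle adduct, settled at all times (K = 8.60 /M, ΔH = 42.0 kJ/mol)
    catalyst intermediate C ⇌ released group + catalyst intermediate D (K = 0.410 M, k = 4.90 /s, Ea = 60.0 kJ/mol, ΔH = −75.0 kJ/mol)
    catalyst intermediate D → free catalyst + target (k = 71.0 /s, Ea = 62.0 kJ/mol)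
    catalyst intermediate A ⇌ catalyst intermediate B (K = 0.620, k = 2.10 /s, Ea = 62.0 kJ/mol, ΔH = −54.0 kJ/mol)
    (constants at 20 °C)

On that count each flask has made 113 turnovers against the bill of 113. Monday's stops there because the coupling partner is depleted, with 0% of it left and 39.5% of the substrate still standing; the same run with that depletion taken away gives 100%. A neighbour of Monday's charged with 0.360 equiv of partner has a bill of 67.9 turnovers, and it ends at 36.0% of target.

All runs were generated by integration for an exercise; the scatter is artificial.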